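The incoming ligand decays.

common to all: protic impurity 0.100 mM; time 30 s
- beta: starting complex 0.0050 M (fed, over 12 s); incoming ligand 0.600 equiv; all else is in the flask from the start; the feed brings no volume worth counting
- alpha: starting complex 0.0050 M; incoming ligand 0.600 equiv (fed, over 12 s); all else is in the flask from the start; the feed brings no volume worth counting
- gamma: starting complex 0.0050 M (fed, over 3.0 s); incoming ligand 0.600 equiv; all else is in the flask from the start; the feed brings no volume worth counting
- epsilon: starting complex 0.0050 M; incoming ligand 0.600 equiv (in portions, 3, over 12 s); first portion at the start, last at 12 s
- zeta: starting complex 0.0050 M; incoming ligand 0.600 equiv; everything together at the start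

    complex with three exchanged + incoming ligand → leaving ligand + complex with four exchanged (k1 = 0.31 M⁻¹ s⁻¹)
    complex with one exchanged + incoming ligand → leaving ligand + complex with two exchanged (k2 = 51 M⁻¹ s⁻¹)
    incoming ligand → decomposed reagent (k3 = 0.41 s⁻¹)
    starting complex + incoming ligand → leaving ligand + complex with one exchanged (k4 = 8.9 M⁻¹ s⁻¹)
    complex with two exchanged + incoming ligand → leaving ligand + complex with three exchanged (k5 = 6.8 M⁻¹ s⁻¹)
    starting complex ⇌ dormant form (K6 = 2.6, k6 = 0.043 s⁻¹)
    protic impurity + starting complex → quenched substrate (k7 = 220 M⁻¹ s⁻¹)

- the flask with the highest share of complex with one exchanged in complex with one exchanged plus complex with two exchanged ("all alike" if they lie within 1.5 percentage points) (beta / alpha / gamma / epsilon / zeta / all alike)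
- share of complex with one exchanged in complex with one exchanged plus complex with two exchanged at the end, beta
- share of complex with one exchanged in complex with one exchanged plus complex with two exchanged at the end, alpha
- share of complex with one exchanged in complex with one exchanged plus complex with two exchanged at the end, gamma
- share of complex with one exchanged in complex with one exchanged plus complex with two exchanged at the end, epsilon
- share of complex with one exchanged in complex with one exchanged plus complex with two exchanged at the end, zeta

The incoming ligand is the limiting reagent at 0.600 equiv, so the reckoning by hand starts from its balance:

ligand charged = decomposed reagent + leaving ligand + ligand still present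

Decomposition takes the ligand at 0.41 s⁻¹, and exchange on the full charge of starting complex at 0.0445 s⁻¹. So nearly all of it becomes decomposed reagent. The time integral of the ligand concentration, its exposure, is therefore close to the ligand charged divided by the decomposition constant, and the dosing does not enter this line. Multiplied by the constant of the second exchange, 51 M⁻¹ s⁻¹, the exposure gives:

second-exchange number = 0.373

This second-exchange number is the exponent that a complex with one exchanged would face over the whole exposure. A complex made partway through faces the part still to come, so:

share ≈ exp(−number × mean fraction of exposure still to come)

The first setting is the ligand's dosing. In zeta the ligand's lifetime of 2.44 s is shorter than the 23.3 s that the forward step alone needs on average to take the starting complex to the dormant form, so the starting complex changes little while the ligand lasts. The first exchange then runs evenly along the exposure, the fraction is 0.5, and the share is 83.0 %. Dosing in alpha and portions in epsilon stretch the clock but leave the exposure, so by hand both stay near that figure.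

The second setting is the feed of starting complex. In beta the feed lasts longer than the ligand lives, so the starting complex grows with time while the ligand decays. Weighted that way, the fraction still to come is 1/4, and the share is 91.1 %. Gamma's feed is shorter, so by hand its share lies between these two.

The third setting is concentration. At fixed equivalents and fixed constants the number as reckoned above is proportional to the starting complex, so by hand a richer flask carries a larger exponent.

The forecast gives 92 % for beta, 90 % for gamma, 85.5 % for zeta, 84 % for alpha and 84 % for epsilon, and names beta. Its ground is that “Feeding the starting complex into ligand that is already decaying makes the first-exchanged complex form late”. For zeta it stands above the hand's figure.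

Beta ends highest at 91.1 %, as forecast, followed by gamma at 89.3 %, zeta at 84.3 %, alpha at 83.5 % and epsilon at 83.1 %. In zeta the decomposed reagent stands at 0.00270 M after 30.0 s. That amount divided by the decomposition constant is the exposure itself, so the number for zeta becomes 0.336, and the fraction 0.5 gives 84.5 %.

The neighbour of beta, with 0.013 M of starting complex at the same equivalents and feed, has a number of 0.970, and the fraction 1/4 gives 78.5 %. The computed flask gives 80.2 %.

The constants used here were chosen freely; what happens was integrated by code.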